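**Retrosynthetic overview**
- Feature used: ring A of the coumarin (C4a, C5, C6, C7, C8, C8a) is a pentasubstituted phloroglucinol ring. The run C5–OH / C6–prenyl / C7–OMe / C8–H is the substitution pattern that a vinylketene + 1-methoxyalkyne benzannulation produces.
- Key cut: C5–C8 are removed from ring A by breaking C4a–C5, C5–C6, C7–C8 and C8–C8a. This leads back to a 3-aryl-6-(diazoacetyl)-2-pyranone and MeO–C≡C–CH2CH=CMe2. The lactone ring exists first and the benzene ring is grown onto it, the reverse of usual coumarin logic.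
- The pyranone comes from an arylacetate enolate and a β-ethoxyvinyl α-keto ester (C3–C4 bond, then O1–C2 lactonisation).
- Ring order: ring B (bought), then the pyranone ring, then ring A. The two allyl ethers on ring B are removed last with Pd(0).

Key step: step 5

Remark on the chemistry: the target SMILES holds no stereocentre and no stereogenic C=C (the prenyl alkene carries two methyl groups). The compound is therefore achiral and the route needs no stereocontrol. All four building blocks are taken as catalogue chemicals.

**Step 1**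
Reactants: 1 methyl 2-(2,4-dihydroxyphenyl)acetate
Product: 2 methyl 2-[2,4-bis(allyloxy)phenyl]acetate
Conditions: allyl bromide (2.5 equiv), K2CO3 (3 equiv), acetone, reflux
Reagents that add atoms: allyl bromide, C=CCBr
Why: Williamson etherification, in which K2CO3 deprotonates only the phenols and O-allylation should outrun lactonisation of the 2-phenoxide onto the ester; allyl is chosen because it should survive base, hot aqueous acid, acid chloride formation and light, and it leaves under neutral Pd(0) conditions that spare prenyl, OMe and lactone.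

**Step 2**
Reactants: 2 methyl 2-[2,4-bis(allyloxy)phenyl]acetate, 3 ethyl (E)-4-ethoxy-2-oxobut-3-enoate
Product: 6 3-[2,4-bis(allyloxy)phenyl]-2-oxo-2H-pyran-6-carboxylic acid, via dienol diester 4 (not isolated), via pyranone ethyl ester 5 (not isolated)
Conditions: KOt-Bu (1.1 equiv), THF, −78 °C; 3, −78 → 0 °C; then 4 M aq HCl–AcOH, 90 °C
Reagents that add atoms: water, O
Why: Addition–elimination of the ester enolate at the β-ethoxyvinyl carbon (vinylogous acyl substitution, as in 2-pyranone syntheses from β-alkoxyvinyl ketones) should give the oxalocrotonate-type dienolate of the classical 2-pyranone-6-carboxylic acid synthesis, and in hot HCl its E/Z isomers equilibrate through the keto form, the enol oxygen lactonises onto the methyl ester and the ethyl ester is hydrolysed.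

**Step 3**
Reactants: 6 3-[2,4-bis(allyloxy)phenyl]-2-oxo-2H-pyran-6-carboxylic acid
Product: 8 3-[2,4-bis(allyloxy)phenyl]-6-(2-diazoacetyl)-2H-pyran-2-one, via acid chloride 7 (not isolated)
Conditions: (COCl)2, DMF (cat.), CH2Cl2, 0 °C → rt, evaporate; TMSCHN2 (2 equiv), THF–MeCN, 0 °C
Reagents that add atoms: oxalyl chloride, O=C(Cl)C(=O)Cl (the chlorine of 7 only); trimethylsilyldiazomethane, C[Si](C)(C)C=[N+]=[N-]
Why: Acylation of a diazoalkane by an acid chloride (first stage of the Arndt–Eistert sequence), which at 0 °C should be faster than dipolar cycloaddition because both ring C=C bonds of the pyranone are trisubstituted.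

**Step 4**
Reactants: 9 2-chloro-1,1-dimethoxyethane (chloroacetaldehyde dimethyl acetal), 10 1-bromo-3-methylbut-2-ene (prenyl bromide)
Product: 12 1-methoxy-5-methylhex-4-en-1-yne, via sodium methoxyacetylide 11 (not isolated)
Conditions: NaNH2 (3.0 equiv), liq. NH3, −33 °C; then 10, −78 → −33 °C; H2O, pentane
Reagents that add atoms: sodium amide, [NH2-].[Na+] (the sodium of 11 only)
Why: This is the standard 1-alkoxy-1-alkyne preparation, in which two eliminations (HCl, MeOH) and a deprotonation of the haloacetal give the alkoxyacetylide that is alkylated in situ by SN2, and exactly three equivalents of amide leave no strong base to isomerise the skipped enyne.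

**Step 5**
Reactants: 8 3-[2,4-bis(allyloxy)phenyl]-6-(2-diazoacetyl)-2H-pyran-2-one, 12 1-methoxy-5-methylhex-4-en-1-yne
Product: 17 3-[2,4-bis(allyloxy)phenyl]-5-hydroxy-7-methoxy-6-(3-methylbut-2-enyl)-2H-chromen-2-one, via pyranonylketene 13 (not isolated), via cyclobutenone 14 (not isolated), via dienylketene 15 (not isolated), via cyclohexadienone 16 (not isolated)
Conditions: 12 (2 equiv), ClCH2CH2Cl (0.05 M, degassed), 440 nm LED, 20 °C until N2 evolution ends; then dark, 80 °C
Reagents that add atoms: none
Why: Proposed new method: visible-light Wolff rearrangement of 8 (1,2-shift of pyranone C6 from the carbonyl to the diazo carbon, N2 lost) should give ketene 13, whose electrophilic C=O carbon is attacked by the nucleophilic, prenyl-bearing carbon of ynol ether 12 in a regiospecific [2+2] to cyclobutenone 14; at 80 °C 14 opens (4π, conrotatory, reversible) to dienylketene 15, which closes by a 6π disrotatory electrocyclisation onto C5 of the pyranone to dienone 16 and tautomerises to phenol 17. The closest known reaction type is the Danheiser benzannulation in its diazo ketone version, shown for cycloalkenyl, aryl and five-membered heteroaryl diazo ketones with alkoxy-, silyloxy- and aminoalkynes; a 2-pyranone as the vinyl partner, which makes a coumarin, is the new element. One ring stays closed, benzene ring A, through the new bonds C8–C8a (Wolff shift), C5–C6 and C7–C8 ([2+2]) and C4a–C5 (6π), so that C5 and C8 come from the diazoacetyl group and C6 and C7 from the alkyne. No stereocentre remains, because the one in 14 and the one in 16 (both racemic) are erased by ring opening and by enolisation. The regiochemistry (free OH at C5, prenyl at C6, OMe at C7, H at C8) needs only the polarisation of the ynol ether and the fact that C5–H is the sole ring position next to the ketene-bearing C6. Chemoselectivity rests on 440 nm light that reaches the diazo ketone n–π* band but should not drive pyranone valence isomerisation, on a ketene [2+2] at 20 °C that should be faster than an inverse-demand Diels–Alder reaction at the C3,C6-disubstituted pyranone diene, on the ynol ether being far more nucleophilic than the prenyl and allyl alkenes, and on forming the phenol only in the dark thermal stage when no ketene 13 is left to acylate it.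

**Step 6**
Reactants: 17 3-[2,4-bis(allyloxy)phenyl]-5-hydroxy-7-methoxy-6-(3-methylbut-2-enyl)-2H-chromen-2-one
Product: 18 3-(2,4-dihydroxyphenyl)-5-hydroxy-7-methoxy-6-(3-methylbut-2-enyl)-2H-chromen-2-one (target)
Conditions: Pd(PPh3)4 (5 mol %), morpholine (10 equiv), THF, rt
Reagents that add atoms: none
Why: Tsuji–Trost deallylation, in which Pd(0) ionises only the allyl aryl ethers and excess morpholine traps the π-allyl fragment before it can C-allylate the phenols, while the acid-sensitive ortho-prenylphenol, the methyl ether and the lactone have no leaving group for Pd(0) and should stay untouched.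

**Compound list**
1 | methyl 2-(2,4-dihydroxyphenyl)acetate | COC(=O)Cc1ccc(O)cc1O | starting material
2 | methyl 2-[2,4-bis(allyloxy)phenyl]acetate | COC(=O)Cc1ccc(OCC=C)cc1OCC=C | intermediate
3 | ethyl (E)-4-ethoxy-2-oxobut-3-enoate | CCO/C=C/C(=O)C(=O)OCC | starting material
4 | 1-ethyl 6-methyl 5-[2,4-bis(allyloxy)phenyl]-2-hydroxyhexa-2,4-dienedioate (formed as potassium salt, equilibrating E/Z mixture) | CCOC(=O)C(O)=CC=C(C(=O)OC)c1ccc(OCC=C)cc1OCC=C | intermediate
5 | ethyl 3-[2,4-bis(allyloxy)phenyl]-2-oxo-2H-pyran-6-carboxylate | CCOC(=O)c1ccc(-c2ccc(OCC=C)cc2OCC=C)c(=O)o1 | intermediate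
6 | 3-[2,4-bis(allyloxy)phenyl]-2-oxo-2H-pyran-6-carboxylic acid | OC(=O)c1ccc(-c2ccc(OCC=C)cc2OCC=C)c(=O)o1 | intermediate
7 | 3-[2,4-bis(allyloxy)phenyl]-2-oxo-2H-pyran-6-carbonyl chloride | ClC(=O)c1ccc(-c2ccc(OCC=C)cc2OCC=C)c(=O)o1 | intermediate
8 | 3-[2,4-bis(allyloxy)phenyl]-6-(2-diazoacetyl)-2H-pyran-2-one | [N-]=[N+]=CC(=O)c1ccc(-c2ccc(OCC=C)cc2OCC=C)c(=O)o1 | intermediate
9 | 2-chloro-1,1-dimethoxyethane | COC(CCl)OC | starting material
10 | 1-bromo-3-methylbut-2-ene | CC(C)=CCBr | starting material
11 | sodium methoxyacetylide | COC#[C-].[Na+] | intermediate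
12 | 1-methoxy-5-methylhex-4-en-1-yne | COC#CCC=C(C)C | intermediate
13 | 3-[2,4-bis(allyloxy)phenyl]-6-(2-oxoethenyl)-2H-pyran-2-one (ketene) | O=C=Cc1ccc(-c2ccc(OCC=C)cc2OCC=C)c(=O)o1 | intermediate
14 | 3-[2,4-bis(allyloxy)phenyl]-6-[2-methoxy-3-(3-methylbut-2-enyl)-4-oxocyclobut-2-enyl]-2H-pyran-2-one (racemic) | COC1=C(CC=C(C)C)C(=O)C1c1ccc(-c2ccc(OCC=C)cc2OCC=C)c(=O)o1 | intermediate
15 | dienylketene, ketenyl carbon and pyranonyl group cis on the enol ether C=C | O=C=C(CC=C(C)C)/C(OC)=C\c1ccc(-c2ccc(OCC=C)cc2OCC=C)c(=O)o1 | intermediate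
16 | 3-[2,4-bis(allyloxy)phenyl]-7-methoxy-6-(3-methylbut-2-enyl)-4aH-chromene-2,5-dione (racemic) | COC1=C(CC=C(C)C)C(=O)C2C=C(c3ccc(OCC=C)cc3OCC=C)C(=O)OC2=C1 | intermediate
17 | 3-[2,4-bis(allyloxy)phenyl]-5-hydroxy-7-methoxy-6-(3-methylbut-2-enyl)-2H-chromen-2-one | COc1cc2oc(=O)c(-c3ccc(OCC=C)cc3OCC=C)cc2c(O)c1CC=C(C)C | intermediate
18 | 3-(2,4-dihydroxyphenyl)-5-hydroxy-7-methoxy-6-(3-methylbut-2-enyl)-2H-chromen-2-one | COc1cc2oc(=O)c(-c3ccc(O)cc3O)cc2c(O)c1CC=C(C)C | target

**Total step count:** 6
**Longest linear sequence:** 5 (steps 1, 2, 3, 5, 6; step 4 is the side branch)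

**Steps most likely to fail**

1. Step 5 (Proposed new method).
   - What may go wrong: the pyranone may be excited and undergo valence isomerisation. The ynol ether may add across C3/C6 of the pyranone in an inverse-demand cycloaddition with loss of CO2. The ketene may dimerise, or the 6π closure onto the lactone ring may be sluggish.
   - Fallback (known chemistry): ring A is bought and the prenyl group is placed by an aromatic Claisen rearrangement. It sets out from 2 and comes back at 17. Compound 2 is saponified (LiOH, THF–H2O) to 2-[2,4-bis(allyloxy)phenyl]acetic acid F1. This acid is condensed with purchased, C2-symmetric 2,6-dihydroxy-4-methoxybenzaldehyde F2 in a Perkin–Oglialoro reaction (Ac2O, Et3N, 110 °C). Both ortho hydroxyls of F2 are equivalent, so only one lactone can form, 5-acetoxy-3-[2,4-bis(allyloxy)phenyl]-7-methoxycoumarin F3. Methanolysis (K2CO3, MeOH) gives 3-[2,4-bis(allyloxy)phenyl]-5-hydroxy-7-methoxycoumarin F4. O-Alkylation with 3-chloro-3-methylbut-1-yne (DBU, CuCl2 cat., MeCN, 0 °C) gives the 5-(2-methylbut-3-yn-2-yloxy)coumarin F5. Lindlar semihydrogenation gives the 5-(2-methylbut-3-en-2-yloxy)coumarin F6. Heating F6 (N,N-diethylaniline, about 120 °C, well below the range in which simple allyl aryl ethers rearrange) should deliver the prenyl group by [3,3] shift to C6, the only free ortho position, and give 17.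

2. Step 2.
   - What may go wrong: the enolate may attack the keto or ester carbonyl of the α-keto ester instead of the vinylogous carbon. Allyl ethers may be partly lost in the hot acid.
   - Fallback: a different bond is made, C5–C6 by a vinylogous Claisen condensation. It sets out from 2 and comes back at 4. The lithium enolate of 2 (LDA, THF, −78 °C) is added to acetaldehyde to give methyl 2-[2,4-bis(allyloxy)phenyl]-3-hydroxybutanoate F7. This is converted (MsCl, Et3N) into methyl 2-[2,4-bis(allyloxy)phenyl]-3-(methylsulfonyloxy)butanoate F8, and elimination with DBU gives methyl 2-[2,4-bis(allyloxy)phenyl]but-2-enoate F9. γ-Deprotonation of F9 (KOt-Bu, THF) and acylation by diethyl oxalate follow the classical oxalocrotonate condensation. α-Acylation would give a non-enolisable, reversible adduct, so the reaction should funnel to the potassium salt of 4. Compound 4 is then cyclised as in step 2, if necessary in two milder stages (TsOH in toluene, then dilute HCl in dioxane).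

3. Step 3.
   - What may go wrong: 1,3-dipolar cycloaddition of the diazoalkane to a pyranone C=C bond may compete with acylation. Adventitious HCl may destroy the diazo ketone.
   - Fallback: the diazo group is installed by diazo transfer instead of by acylation. It sets out from 7 and comes back at 8. A Stille acylation of 7 (Me4Sn, BnPdCl(PPh3)2 cat., THF, 60 °C) gives 6-acetyl-3-[2,4-bis(allyloxy)phenyl]-2H-pyran-2-one F10. Kinetic enolisation (LiHMDS, THF, −78 °C) and trapping with 2,2,2-trifluoroethyl trifluoroacetate give 3-[2,4-bis(allyloxy)phenyl]-6-(4,4,4-trifluoro-3-oxobutanoyl)-2H-pyran-2-one F11. Detrifluoroacetylative diazo transfer (MsN3, Et3N, H2O, MeCN, rt) then gives 8.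

**Further compounds**
F1 | step 5 | 2-[2,4-bis(allyloxy)phenyl]acetic acid | OC(=O)Cc1ccc(OCC=C)cc1OCC=C
F2 | step 5 | 2,6-dihydroxy-4-methoxybenzaldehyde (purchased) | COc1cc(O)c(C=O)c(O)c1
F3 | step 5 | 5-acetoxy-3-[2,4-bis(allyloxy)phenyl]-7-methoxycoumarin | COc1cc2oc(=O)c(-c3ccc(OCC=C)cc3OCC=C)cc2c(OC(C)=O)c1
F4 | step 5 | 3-[2,4-bis(allyloxy)phenyl]-5-hydroxy-7-methoxycoumarin | COc1cc2oc(=O)c(-c3ccc(OCC=C)cc3OCC=C)cc2c(O)c1
F5 | step 5 | 3-[2,4-bis(allyloxy)phenyl]-7-methoxy-5-(2-methylbut-3-yn-2-yloxy)coumarin | COc1cc2oc(=O)c(-c3ccc(OCC=C)cc3OCC=C)cc2c(OC(C)(C)C#C)c1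
F6 | step 5 | 3-[2,4-bis(allyloxy)phenyl]-7-methoxy-5-(2-methylbut-3-en-2-yloxy)coumarin | COc1cc2oc(=O)c(-c3ccc(OCC=C)cc3OCC=C)cc2c(OC(C)(C)C=C)c1
F7 | step 2 | methyl 2-[2,4-bis(allyloxy)phenyl]-3-hydroxybutanoate (racemic diastereomer mixture) | COC(=O)C(C(C)O)c1ccc(OCC=C)cc1OCC=C
F8 | step 2 | methyl 2-[2,4-bis(allyloxy)phenyl]-3-(methylsulfonyloxy)butanoate (racemic diastereomer mixture) | COC(=O)C(C(C)OS(C)(=O)=O)c1ccc(OCC=C)cc1OCC=C
F9 | step 2 | methyl 2-[2,4-bis(allyloxy)phenyl]but-2-enoate (E/Z mixture) | COC(=O)C(=CC)c1ccc(OCC=C)cc1OCC=C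
F10 | step 3 | 6-acetyl-3-[2,4-bis(allyloxy)phenyl]-2H-pyran-2-one | CC(=O)c1ccc(-c2ccc(OCC=C)cc2OCC=C)c(=O)o1
F11 | step 3 | 3-[2,4-bis(allyloxy)phenyl]-6-(4,4,4-trifluoro-3-oxobutanoyl)-2H-pyran-2-one | O=C(CC(=O)C(F)(F)F)c1ccc(-c2ccc(OCC=C)cc2OCC=C)c(=O)o1
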